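The route rests on cutting two neighbouring bonds of ring A at once, C6–C(=O) and C7–O, which leads back to a 5-methoxy-2,2-dimethyl-2H-chromen-6,7-yne. In the key step this aryne, released by fluoride from its 6-silyl 7-triflate, inserts into the C–O bond of a cesium carboxylate that carries ring B and the second carbonyl as a dimethyl ketal. The C5 methoxy group beside the triple bond sends the carboxylate oxygen to C7 and the carbanion to C6, where it captures the acyl group. One operation thus joins both halves at the most hindered ring carbon and sets the free C7 hydroxyl beside the C5 methyl ether; ketal hydrolysis then gives the benzil.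

Key step: step 11

Assumption: the target is taken as the open 2-hydroxybenzil, which the C7–OH···O=C hydrogen bond should favour over the cyclic hemiketal. The target has no stereocenter, and the only stereogenic intermediate (6) is racemic and is destroyed in the same step.

Step 1
Reactants: 1 phloroglucinol; 2 3-methylbut-2-enoic acid
Product: 3 5,7-dihydroxy-2,2-dimethylchroman-4-one
Conditions: P4O10, MeSO3H, 70 °C
Reagents that add atoms: none
Why: Friedel–Crafts acylation of the electron-rich triphenol by the unsaturated acid followed by intramolecular oxa-Michael addition closes the pyranone, and the threefold symmetry of 1 leaves no regiochemical choice.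

Step 2
Reactants: 3 5,7-dihydroxy-2,2-dimethylchroman-4-one
Product: 4 5-hydroxy-2,2-dimethyl-4-oxochroman-7-yl N,N-diethylcarbamate
Conditions: Et2NCOCl (1.05 equiv), K2CO3, MeCN, reflux
Reagents that add atoms: N,N-diethylcarbamoyl chloride, CCN(CC)C(Cl)=O
Why: Chemoselective O-carbamoylation, because the C5 hydroxyl is tied up in a hydrogen bond to the C4 carbonyl and only the free, more acidic C7 hydroxyl should be acylated; the tertiary carbamate later serves as metalation director.

Step 3
Reactants: 4 5-hydroxy-2,2-dimethyl-4-oxochroman-7-yl N,N-diethylcarbamate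
Product: 5 5-methoxy-2,2-dimethyl-4-oxochroman-7-yl N,N-diethylcarbamate
Conditions: MeI, K2CO3, DMF, 50 °C
Reagents that add atoms: iodomethane, CI
Why: Williamson ether synthesis on the chelated C5 phenol, which needs the polar solvent and warming, while the tertiary carbamate is inert to carbonate.

Step 4
Reactants: 5 5-methoxy-2,2-dimethyl-4-oxochroman-7-yl N,N-diethylcarbamate
Product: 7 5-methoxy-2,2-dimethyl-2H-chromen-7-yl N,N-diethylcarbamate, via racemic chroman-4-ol carbamate 6 (not isolated)
Conditions: NaBH4, MeOH/THF, 0 °C to rt; then p-TsOH·H2O (cat.), toluene, 80 °C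
Reagents that add atoms: none
Why: Hydride reduction of the aryl ketone gives benzylic alcohol 6, and acid-catalysed E1 dehydration through the benzylic cation stabilised by the ortho and para oxygens should install the C3=C4 alkene.

Step 5
Reactants: 7 5-methoxy-2,2-dimethyl-2H-chromen-7-yl N,N-diethylcarbamate
Product: 9 5-methoxy-2,2-dimethyl-6-(trimethylsilyl)-2H-chromen-7-yl N,N-diethylcarbamate, via 6-lithio carbamate 8 (not isolated)
Conditions: s-BuLi, TMEDA, THF, −78 °C; then Me3SiCl, −78 °C to rt
Reagents that add atoms: chlorotrimethylsilane, C[Si](C)(C)Cl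
Why: Directed ortho-metalation, in which the carbamate carbonyl and the C5 methoxy oxygen should jointly acidify and coordinate at C6–H in preference to C8–H, whose second neighbour is the pyran oxygen hindered by the gem-dimethyl group; silylation at −78 °C should outrun the anionic ortho-Fries shift.

Step 6
Reactants: 9 5-methoxy-2,2-dimethyl-6-(trimethylsilyl)-2H-chromen-7-yl N,N-diethylcarbamate
Product: 10 5-methoxy-2,2-dimethyl-6-(trimethylsilyl)-2H-chromen-7-ol
Conditions: LiAlH4, THF, 0 °C to 40 °C; aq. potassium sodium tartrate (KNaC4H4O6) work-up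
Reagents that add atoms: none
Why: Reductive cleavage of the aryl carbamate by hydride addition to its carbonyl and expulsion of the aryloxide; the alkene, the aryl–silicon bond and the ethers are inert to LiAlH4.

Step 7
Reactants: 10 5-methoxy-2,2-dimethyl-6-(trimethylsilyl)-2H-chromen-7-ol
Product: 11 5-methoxy-2,2-dimethyl-6-(trimethylsilyl)-2H-chromen-7-yl trifluoromethanesulfonate
Conditions: PhNTf2, DBU, MeCN, rt to 40 °C
Reagents that add atoms: N-phenylbis(trifluoromethanesulfonimide), O=S(=O)(N(c1ccccc1)S(=O)(=O)C(F)(F)F)C(F)(F)F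
Why: O-Sulfonylation of the phenoxide with a mild triflyl donor under base, which avoids acid and so the protodesilylation of the electron-rich aryl silane.

Step 8
Reactants: 12 2-(4-hydroxyphenyl)-2-oxoacetic acid
Product: 13 methyl 2-(4-hydroxyphenyl)-2,2-dimethoxyacetate
Conditions: HC(OMe)3, MeOH, H2SO4 (cat.), reflux; NaHCO3 quench before concentration
Reagents that add atoms: trimethyl orthoformate, COC(OC)OC; methanol, CO
Why: Fischer esterification and acid-catalysed ketalisation of the activated α-keto carbonyl run together, the orthoformate removing water, and the base quench protects the ketal during isolation.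

Step 9
Reactants: 13 methyl 2-(4-hydroxyphenyl)-2,2-dimethoxyacetate; 14 1-bromo-3-methylbut-2-ene
Product: 15 methyl 2,2-dimethoxy-2-[4-(3-methylbut-2-enyloxy)phenyl]acetate
Conditions: K2CO3, acetone, reflux
Reagents that add atoms: none
Why: Williamson ether synthesis by SN2 attack of the phenoxide at the primary allylic bromide; ester and ketal are stable to carbonate.

Step 10
Reactants: 15 methyl 2,2-dimethoxy-2-[4-(3-methylbut-2-enyloxy)phenyl]acetate
Product: 16 cesium 2,2-dimethoxy-2-[4-(3-methylbut-2-enyloxy)phenyl]acetate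
Conditions: CsOH·H2O (1.0 equiv), MeOH/H2O, rt to 40 °C; evaporation, azeotropic drying (toluene), high vacuum
Reagents that add atoms: cesium hydroxide monohydrate, [Cs+].[OH-].O
Why: Saponification (BAc2) of the methyl ester activated by two α-oxygens; the product is kept as its dry cesium salt, which protects the ketal from acid and is the nucleophile of the key step.

Step 11
Reactants: 11 5-methoxy-2,2-dimethyl-6-(trimethylsilyl)-2H-chromen-7-yl trifluoromethanesulfonate; 16 cesium 2,2-dimethoxy-2-[4-(3-methylbut-2-enyloxy)phenyl]acetate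
Product: 18 1-(7-hydroxy-5-methoxy-2,2-dimethyl-2H-chromen-6-yl)-2,2-dimethoxy-2-[4-(3-methylbut-2-enyloxy)phenyl]ethan-1-one, via chromen-6,7-yne 17 (not isolated)
Conditions: 16 (1.5 equiv), CsF (3 equiv), THF, 125 °C, sealed tube; then aq. NH4Cl
Reagents that add atoms: none
Why: Fluoride attacks silicon of 11 and triflate leaves to give aryne 17; the carboxylate oxygen of 16 should add at C7, the terminus remote from the C5 methoxy group, because this places the developing carbanion at C6 where the σ-withdrawing methoxy oxygen stabilises it and because the bent aryne is flatter and more electrophilic at C7. The C6 carbanion then attacks the neighbouring ester carbonyl in a 4-exo-trig closure to a transient four-membered alkoxide that opens to the chelated ortho-acyl phenoxide, a net 1,3 O-to-C acyl shift of the anionic Fries type. The closest known reaction type is the fluoride-induced insertion of arynes into the C–O bond of carboxylic acids to give ortho-hydroxyaryl ketones. No ring of the product and no stereocenter is formed. The step needs regioselectivity at the triple bond, which the C5 methoxy group secures, and acyl capture in preference to protonation or other carbanion pathways, which is secured by the dry cesium salt (no acidic proton), by the absence of α-hydrogens in 16 and by the ketal mask that leaves the ester carbonyl as the only electrophile within reach.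

Step 12
Reactants: 18 1-(7-hydroxy-5-methoxy-2,2-dimethyl-2H-chromen-6-yl)-2,2-dimethoxy-2-[4-(3-methylbut-2-enyloxy)phenyl]ethan-1-one
Product: 19 Ficucaricone C
Conditions: 1 M aq. HCl, THF, rt
Reagents that add atoms: water, O
Why: Acid-catalysed ketal hydrolysis through an oxocarbenium ion stabilised by the para-alkoxyphenyl ring; dilute acid at room temperature should spare the aryl prenyl ether and the chromene, and the product should rest as the hydrogen-bonded open 2-hydroxybenzil.

Compound list
1 | phloroglucinol (benzene-1,3,5-triol) | Oc1cc(O)cc(O)c1 | starting material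
2 | 3-methylbut-2-enoic acid | CC(C)=CC(=O)O | starting material
3 | 5,7-dihydroxy-2,2-dimethylchroman-4-one | CC1(C)CC(=O)c2c(O)cc(O)cc2O1 | intermediate
4 | 5-hydroxy-2,2-dimethyl-4-oxochroman-7-yl N,N-diethylcarbamate | CCN(CC)C(=O)Oc1cc(O)c2c(c1)OC(C)(C)CC2=O | intermediate
5 | 5-methoxy-2,2-dimethyl-4-oxochroman-7-yl N,N-diethylcarbamate | CCN(CC)C(=O)Oc1cc(OC)c2c(c1)OC(C)(C)CC2=O | intermediate
6 | 4-hydroxy-5-methoxy-2,2-dimethylchroman-7-yl N,N-diethylcarbamate (racemic, formed in the flask) | CCN(CC)C(=O)Oc1cc(OC)c2c(c1)OC(C)(C)CC2O | intermediate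
7 | 5-methoxy-2,2-dimethyl-2H-chromen-7-yl N,N-diethylcarbamate | CCN(CC)C(=O)Oc1cc(OC)c2C=CC(C)(C)Oc2c1 | intermediate
8 | 6-lithio-5-methoxy-2,2-dimethyl-2H-chromen-7-yl N,N-diethylcarbamate (formed in the flask) | CCN(CC)C(=O)Oc1cc2OC(C)(C)C=Cc2c(OC)c1[Li] | intermediate
9 | 5-methoxy-2,2-dimethyl-6-(trimethylsilyl)-2H-chromen-7-yl N,N-diethylcarbamate | CCN(CC)C(=O)Oc1cc2OC(C)(C)C=Cc2c(OC)c1[Si](C)(C)C | intermediate
10 | 5-methoxy-2,2-dimethyl-6-(trimethylsilyl)-2H-chromen-7-ol | COc1c2C=CC(C)(C)Oc2cc(O)c1[Si](C)(C)C | intermediate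
11 | 5-methoxy-2,2-dimethyl-6-(trimethylsilyl)-2H-chromen-7-yl trifluoromethanesulfonate | COc1c2C=CC(C)(C)Oc2cc(OS(=O)(=O)C(F)(F)F)c1[Si](C)(C)C | intermediate
12 | 2-(4-hydroxyphenyl)-2-oxoacetic acid | OC(=O)C(=O)c1ccc(O)cc1 | starting material
13 | methyl 2-(4-hydroxyphenyl)-2,2-dimethoxyacetate | COC(=O)C(OC)(OC)c1ccc(O)cc1 | intermediate
14 | 1-bromo-3-methylbut-2-ene (prenyl bromide) | CC(C)=CCBr | starting material
15 | methyl 2,2-dimethoxy-2-[4-(3-methylbut-2-enyloxy)phenyl]acetate | COC(=O)C(OC)(OC)c1ccc(OCC=C(C)C)cc1 | intermediate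
16 | cesium 2,2-dimethoxy-2-[4-(3-methylbut-2-enyloxy)phenyl]acetate | [Cs+].[O-]C(=O)C(OC)(OC)c1ccc(OCC=C(C)C)cc1 | intermediate
17 | 5-methoxy-2,2-dimethyl-2H-chromen-6,7-yne (aryne, formed in the flask) | COC1=C2C=CC(C)(C)OC2=CC#C1 | intermediate
18 | 1-(7-hydroxy-5-methoxy-2,2-dimethyl-2H-chromen-6-yl)-2,2-dimethoxy-2-[4-(3-methylbut-2-enyloxy)phenyl]ethan-1-one | COc1c2C=CC(C)(C)Oc2cc(O)c1C(=O)C(OC)(OC)c3ccc(OCC=C(C)C)cc3 | intermediate
19 | Ficucaricone C, 1-(7-hydroxy-5-methoxy-2,2-dimethyl-2H-chromen-6-yl)-2-[4-(3-methylbut-2-enyloxy)phenyl]ethane-1,2-dione | COc1c2c(cc(O)c1C(=O)C(=O)c1ccc(OCC=C(C)C)cc1)OC(C)(C)C=C2 | target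

Total step count: 12. Longest linear sequence: 9 (steps 1 to 7, 11 and 12).

Steps most likely to fail

Step 11. The C6 carbanion may be protonated before the acyl group is transferred, or the aryne may be consumed by ene reaction with the prenyl or chromene alkenes or by self-condensation, so that coupling stops at O-arylation or does not occur. The fallback replaces aryne insertion by polar acylation and sets out from 7 and 15. Ester 15 would be converted with MeNH(OMe)·HCl and i-PrMgCl in THF at −20 °C into the Weinreb amide N-methoxy-N-methyl-2,2-dimethoxy-2-[4-(3-methylbut-2-enyloxy)phenyl]acetamide F1. Carbamate 7 would be lithiated as in step 5 to 8, and 8 added to F1 at −78 °C should give the ketone 6-{2,2-dimethoxy-2-[4-(3-methylbut-2-enyloxy)phenyl]acetyl}-5-methoxy-2,2-dimethyl-2H-chromen-7-yl N,N-diethylcarbamate F2. KOH in EtOH/H2O at reflux should then remove the carbamate, which the ortho-acyl group activates, and the route is rejoined at 18.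

Step 5. Lithiation may partition between C6 and C8, each of which lies between two oxygens, or the carbamoyl group may shift to carbon by anionic ortho-Fries rearrangement before silylation. The fallback replaces directed metalation by chelation-controlled electrophilic substitution and sets out from 4.
- Iodination with benzyltrimethylammonium dichloroiodate (BnMe3N+ ICl2−) and CaCO3 in CH2Cl2/MeOH should occur ortho to the free C5 hydroxyl and give 5-hydroxy-6-iodo-2,2-dimethyl-4-oxochroman-7-yl N,N-diethylcarbamate F3.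
- Methylation (MeI, K2CO3, DMF) should give 6-iodo-5-methoxy-2,2-dimethyl-4-oxochroman-7-yl N,N-diethylcarbamate F4.
- NaBH4 in MeOH should give racemic 4-hydroxy-6-iodo-5-methoxy-2,2-dimethylchroman-7-yl N,N-diethylcarbamate F5.
- n-BuLi (2.2 equiv, THF, −78 °C) would deprotonate the alcohol and exchange iodine for lithium, and excess Me3SiCl should give 5-methoxy-2,2-dimethyl-6-(trimethylsilyl)-4-(trimethylsilyloxy)chroman-7-yl N,N-diethylcarbamate F6.
- K2CO3 in MeOH should free the alcohol to 4-hydroxy-5-methoxy-2,2-dimethyl-6-(trimethylsilyl)chroman-7-yl N,N-diethylcarbamate F7.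
- Dehydration with PPTS (cat.) in toluene at 60 °C should bring the route back at 9.

Step 12. The acid needed to ionise a ketal next to a carbonyl may also cleave the aryl prenyl ether or hydrate the chromene alkene. The fallback moves the prenylation to the end and sets out from 13.
- MOMCl and i-Pr2NEt in CH2Cl2 should give methyl 2,2-dimethoxy-2-[4-(methoxymethoxy)phenyl]acetate F8.
- CsOH·H2O should give cesium 2,2-dimethoxy-2-[4-(methoxymethoxy)phenyl]acetate F9.
- F9 and 11 under the conditions of step 11 should give 1-(7-hydroxy-5-methoxy-2,2-dimethyl-2H-chromen-6-yl)-2,2-dimethoxy-2-[4-(methoxymethoxy)phenyl]ethan-1-one F10.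
- 1 M HCl in MeOH/THF at 40 °C should remove the acetal and the ketal together, with no prenyl ether present, and give 1-(7-hydroxy-5-methoxy-2,2-dimethyl-2H-chromen-6-yl)-2-(4-hydroxyphenyl)ethane-1,2-dione F11.
- Alkylation with 14 (1.0 equiv) and KHCO3 in DMF at rt should take place only at the non-chelated, more acidic ring B hydroxyl and return the route at 19.

Further compounds
F1 | step 11 | N-methoxy-N-methyl-2,2-dimethoxy-2-[4-(3-methylbut-2-enyloxy)phenyl]acetamide | CON(C)C(=O)C(OC)(OC)c1ccc(OCC=C(C)C)cc1
F2 | step 11 | 6-{2,2-dimethoxy-2-[4-(3-methylbut-2-enyloxy)phenyl]acetyl}-5-methoxy-2,2-dimethyl-2H-chromen-7-yl N,N-diethylcarbamate | CCN(CC)C(=O)Oc1cc2OC(C)(C)C=Cc2c(OC)c1C(=O)C(OC)(OC)c1ccc(OCC=C(C)C)cc1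
F3 | step 5 | 5-hydroxy-6-iodo-2,2-dimethyl-4-oxochroman-7-yl N,N-diethylcarbamate | CCN(CC)C(=O)Oc1cc2OC(C)(C)CC(=O)c2c(O)c1I
F4 | step 5 | 6-iodo-5-methoxy-2,2-dimethyl-4-oxochroman-7-yl N,N-diethylcarbamate | CCN(CC)C(=O)Oc1cc2OC(C)(C)CC(=O)c2c(OC)c1I
F5 | step 5 | 4-hydroxy-6-iodo-5-methoxy-2,2-dimethylchroman-7-yl N,N-diethylcarbamate (racemic) | CCN(CC)C(=O)Oc1cc2OC(C)(C)CC(O)c2c(OC)c1I
F6 | step 5 | 5-methoxy-2,2-dimethyl-6-(trimethylsilyl)-4-(trimethylsilyloxy)chroman-7-yl N,N-diethylcarbamate (racemic) | CCN(CC)C(=O)Oc1cc2OC(C)(C)CC(O[Si](C)(C)C)c2c(OC)c1[Si](C)(C)C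
F7 | step 5 | 4-hydroxy-5-methoxy-2,2-dimethyl-6-(trimethylsilyl)chroman-7-yl N,N-diethylcarbamate (racemic) | CCN(CC)C(=O)Oc1cc2OC(C)(C)CC(O)c2c(OC)c1[Si](C)(C)C
F8 | step 12 | methyl 2,2-dimethoxy-2-[4-(methoxymethoxy)phenyl]acetate | COCOc1ccc(cc1)C(OC)(OC)C(=O)OC
F9 | step 12 | cesium 2,2-dimethoxy-2-[4-(methoxymethoxy)phenyl]acetate | [Cs+].[O-]C(=O)C(OC)(OC)c1ccc(OCOC)cc1
F10 | step 12 | 1-(7-hydroxy-5-methoxy-2,2-dimethyl-2H-chromen-6-yl)-2,2-dimethoxy-2-[4-(methoxymethoxy)phenyl]ethan-1-one | COCOc1ccc(cc1)C(OC)(OC)C(=O)c1c(O)cc2OC(C)(C)C=Cc2c1OC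
F11 | step 12 | 1-(7-hydroxy-5-methoxy-2,2-dimethyl-2H-chromen-6-yl)-2-(4-hydroxyphenyl)ethane-1,2-dione | COc1c2C=CC(C)(C)Oc2cc(O)c1C(=O)C(=O)c1ccc(O)cc1
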